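**Assumption:** (2S)-(–)-eriodictyol (natural configuration, from citrus/Eriodictyon or made from hesperidin) is bought enantiopure; its ee is checked by chiral HPLC before use and again on the final product.

## Retrosynthetic overview
1. Prokinawan ⇒ its 3',4',7-triacetate 10 (neutral deacetylation at the end).
2. The C2''=C3'' (E) alkene ⇒ cross-metathesis of 6-allyl flavanone 6 with the 1,1-disubstituted alkenol 9.
3. Key C6–C1'' bond ⇒ Eu(III)-catalysed aromatic Claisen ([3,3]) rearrangement of 5-O-allyl ether 5; C6 is the only open ortho position of O5, so the regiochemistry is fixed.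
4. 5 ⇒ (2S)-eriodictyol by selective triacetylation (chelated 5-OH spared) and Mitsunobu O-allylation.
5. No ring is formed: all three rings and the C2 stereocentre are bought in eriodictyol and kept away from base throughout.

## Route

**Step 1**
Reactants: 1 (2S)-eriodictyol; 2 acetic anhydride
Product: 3 (2S)-3',4',7-tri-O-acetyleriodictyol (5-OH free)
Conditions: Ac2O (3.3 equiv), pyridine, 0 °C → rt, 3 h
Reagents that add atoms: acetic anhydride, CC(=O)OC(C)=O
Why: Selective O-acylation: the 5-OH is hydrogen-bonded to the C4 carbonyl and acylates far more slowly than the 7-, 3'- and 4'-OH, and pyridine is too weak a base to open the flavanone, so C2 is untouched.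

**Step 2**
Reactants: 3; 4 allyl alcohol
Product: 5 (2S)-5-O-allyl-3',4',7-tri-O-acetyleriodictyol
Conditions: allyl alcohol (2 equiv), PPh3, DIAD, THF, 0 °C → rt
Reagents that add atoms: allyl alcohol, C=CCO
Why: Mitsunobu etherification alkylates the only free (chelated) phenol under essentially neutral conditions, so the aryl acetates survive and the base-labile C2 centre is not epimerised.

**Step 3 (key step)**
Reactants: 5
Product: 6 (2S)-6-C-allyl-3',4',7-tri-O-acetyleriodictyol (5-OH regenerated)
Conditions: Eu(fod)3 (10 mol%), PhCl, 90 °C, Ar, 24–48 h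
Reagents that add atoms: none
Why: Aromatic Claisen [3,3]-sigmatropic rearrangement, accelerated by Eu(III) chelation to C4=O/O5, delivers the allyl group to C6 (C4a is blocked), and fast enolisation of the dienone prevents onward Cope migration to C8; no stereocentre is created.

**Step 4**
Reactants: 7 6-methylhept-6-en-2-one; 8 methylmagnesium bromide
Product: 9 2,6-dimethylhept-6-en-2-ol
Conditions: MeMgBr (1.2 equiv), THF, 0 °C; aq. NH4Cl
Reagents that add atoms: methylmagnesium bromide, C[Mg]Br
Why: Grignard 1,2-addition to a methyl ketone gives the achiral tertiary alcohol; the isolated alkene is inert.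

**Step 5**
Reactants: 6; 9 (5 equiv)
Product: 10 (2S)-3',4',7-tri-O-acetylprokinawan, i.e. 6-[(2E)-7-hydroxy-3,7-dimethyloct-2-en-1-yl]-3',4',7-tri-O-acetyleriodictyol
Conditions: Grubbs II (2 × 5 mol%), 1,4-benzoquinone (10 mol%), CH2Cl2, 40 °C, 24 h; E isomer isolated by AgNO3–SiO2 chromatography or prep-HPLC
Reagents that add atoms: none (9 is a reactant; ethylene is lost)
Why: Olefin cross-metathesis of a terminal alkene with a non-homodimerising 1,1-disubstituted alkene gives the trisubstituted olefin with the larger chain trans to ArCH2; expected E:Z is only about 3:1, so the E isomer must be separated, and benzoquinone suppresses allyl-to-propenyl isomerisation.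

**Step 6**
Reactants: 10
Product: 11 prokinawan
Conditions: NH4OAc (10 equiv), MeOH–H2O (4:1), rt, Ar, 8–12 h
Reagents that add atoms: none
Why: Neutral transesterification/hydrolysis of the three activated aryl acetates avoids both base (flavanone ring-opening and C2 racemisation, catechol oxidation) and acid (chroman formation from the 5/7-OH onto the alkene, loss of the tertiary alcohol).

## Compound list
1 | (2S)-eriodictyol | O=C1C[C@@H](c2ccc(O)c(O)c2)Oc2cc(O)cc(O)c12 | starting material
2 | acetic anhydride | CC(=O)OC(C)=O | starting material (reagent)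
3 | (2S)-3',4',7-tri-O-acetyleriodictyol | CC(=O)Oc1cc(O)c2C(=O)C[C@@H](c3ccc(OC(C)=O)c(OC(C)=O)c3)Oc2c1 | intermediate
4 | allyl alcohol | C=CCO | starting material
5 | (2S)-5-O-allyl-3',4',7-tri-O-acetyleriodictyol | CC(=O)Oc1cc(OCC=C)c2C(=O)C[C@@H](c3ccc(OC(C)=O)c(OC(C)=O)c3)Oc2c1 | intermediate
6 | (2S)-6-C-allyl-3',4',7-tri-O-acetyleriodictyol | C=CCc1c(OC(C)=O)cc2c(c1O)C(=O)C[C@@H](c1ccc(OC(C)=O)c(OC(C)=O)c1)O2 | intermediate
7 | 6-methylhept-6-en-2-one | CC(=O)CCCC(C)=C | starting material
8 | methylmagnesium bromide | C[Mg]Br | starting material (reagent)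
9 | 2,6-dimethylhept-6-en-2-ol | C=C(C)CCCC(C)(C)O | intermediate
10 | (2S,2''E)-3',4',7-tri-O-acetylprokinawan | C/C(=C\Cc1c(OC(C)=O)cc2c(c1O)C(=O)C[C@@H](c1ccc(OC(C)=O)c(OC(C)=O)c1)O2)CCCC(C)(C)O | intermediate
11 | prokinawan | C/C(=C\Cc1c(O)cc2c(c1O)C(=O)C[C@@H](c1ccc(O)c(O)c1)O2)CCCC(C)(C)O | target

## Summary
Total steps: 6. Longest linear sequence: 5 (1 → 3 → 5 → 6 → 10 → 11).

Three steps most likely to fail, each with a fallback that changes the approach:

1. **Step 5 (cross-metathesis).** The E:Z ratio is modest (about 3:1) and conversion with a 1,1-disubstituted partner may be incomplete. Fallback: set the geometry in two stereodefined operations. Cross-metathesise 6 with isopropenyl-B(pin), which places boron trans to ArCH2 with high selectivity, then convert to the alkenyl iodide with retention and run a Pd-catalysed Negishi coupling with the alkylzinc from TMS-protected 5-iodo-2-methylpentan-2-ol.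

2. **Step 3 (Eu(III)-Claisen of an unsubstituted allyl ether).** It may be sluggish, or give deallylation or some C8 migration. Fallback: abandon the O→C migration and make 6 by cross-coupling. Iodinate 3 regioselectively at C6, ortho to the free 5-OH (BnMe3N⁺ ICl2⁻, CaCO3), then Stille-couple with allyltributylstannane (Pd(PPh3)4).

3. **Step 6 (and C2 integrity generally).** Deacetylation may be incomplete or cause partial racemisation via the chalcone. Fallback: change the protecting-group strategy from step 1 to silyl ethers (3',4',7-tri-O-TBS, 5-OH free) and finish with fluoride at pH < 7 (HF·pyridine/pyridine, THF, 0 °C), so no acyl cleavage is needed.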